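(The numbers in the tables are calculated from invented constants; the scatter is artificial.)

Slowness in this reaction shows on a line that ought to be straight. J and G go one for one, so in a closed flask with a rate first order in each, the logarithm of cG/cJ climbs steadily, with a slope equal to the rate constant times the fixed excess of G over J, the limiting reagent.

| flask | J | G | Z | remark | time |
|---|---|---|---|---|---|
| beta | 0.050 M | 0.060 M | 50 µM | run made earlier |  |
| theta | 0.050 M | 0.060 M | 34 µM | run made earlier |  |
| alpha | 0.050 M | 0.060 M | 75 µM | run made earlier |  |
| zeta | 0.050 M | 0.12 M | 50 µM | run made earlier |  |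
| north-west | 0.050 M | 0.0600 M (fed, over 30.0 h) | 50 µM | a stirred flask in which G is dosed at a steady rate over 30.0 h without added volume, worked up at 30 h | 30 h |
| south-east | 0.050 M | 0.0600 M | 50 µM | a single well-mixed tank run continuously and read at steady state, 30 h in it on average |  |
| north-east | 0.050 M (fed, over 30.0 h) | 0.0600 M | 50 µM | a stirred flask in which J is dosed at a steady rate over 30.0 h without added volume, worked up at 30 h | 30 h |
| south-west | 0.050 M | 0.0600 M | 50 µM | a closed flask charged with all of it at once and left for 30 h | 30 h |

| run | time / h | D / % |
|---|---|---|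
| beta | 1.00 | 1 |
| beta | 3.00 | 15 |
| beta | 5.00 | 26 |
| beta | 8.00 | 47 |
| beta | 10.0 | 57 |
| beta | 15.0 | 70 |
| beta | 20.0 | 79 |
| theta | 3.00 | 6 |
| theta | 6.00 | 26 |
| theta | 10.0 | 45 |
| theta | 15.0 | 61 |
| theta | 20.0 | 73 |
| theta | 25.0 | 77 |
| alpha | 3.00 | 17 |
| alpha | 6.00 | 43 |
| alpha | 10.0 | 61 |
| alpha | 15.0 | 79 |
| alpha | 20.0 | 82 |
| alpha | 25.0 | 85 |
| zeta | 2.00 | 19 |
| zeta | 6.00 | 73 |
| zeta | 12.0 | 94 |
| zeta | 15.0 | 101 |
| zeta | 25.0 | 101 |

(standard deviation of a reading: 1.5 percentage points)

- the set-up with the highest amount of D at the outlet or at the end, in percent of the J put in ("none" if the first two lie within 2 percentage points) (north-west / south-east / north-east / south-west / none)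
- amount of D at the outlet or at the end, in percent of the J put in, north-west
- amount of D at the outlet or at the end, in percent of the J put in, south-east
- amount of D at the outlet or at the end, in percent of the J put in, north-east
- amount of D at the outlet or at the end, in percent of the J put in, south-west

Take beta past its delay, between 10.0 h and 20.0 h, and you read 0.0287 h⁻¹: this is the pair clock, the hourly rise of ln(cG/cJ).

South-west is beta carried on to 30 h, so the crude bracket runs from beta's last reading, 79%, where cG/cJ stands at 1.95, up to the whole charge of J. Let the clock run on unchanged and my ceiling falls to 87.5%. Theta, which has less Z and is read here over a later stretch, its last two readings, ticks at 0.0143 h⁻¹, slower than the clock read on beta, and carrying beta on at that pace gives my floor, 84.0%; with a scatter of 1.5 percentage points on each reading, both edges are soft. Put the beta clock into the steady balance of the tank south-east, and my ceiling there is 68.8%, below the batch floor. The dosed flasks I place under the batch without a number.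

The forecast names south-west, with 85% there, inside my bracket, and 65%, 64% and 66% for north-west, south-east and north-east, concluding “Batch wins clearly”.

The flask gives south-west as best: south-west 85.6%, north-west 61.5%, south-east 63.0%, north-east 67.2%.

    J + G + X → D + X, rate k1*[J]*[G]*[X]/(1 + ([J]/sat1)) (0.0970 M, k = 110 M⁻² s⁻¹)
    2 X → Q (k = 1.60 M⁻¹ s⁻¹)
    G + Z → X + L (k = 1.90 × 10⁻⁴ M⁻¹ s⁻¹)

South-west's figure means that, from beta's last reading on, the clock averaged 0.0202 h⁻¹, less than the 0.0287 h⁻¹ read earlier. South-west's D stands short of the whole charge of J, and part of that gap is the conversion of 2 X into Q, acting together with the reading at 30 h and not later: without that step south-west reaches 95.8%, and left to 300 h it reaches 99.5%. A neighbour of south-west, the same but charged with 2.0 × 10⁻⁵ M of Z, gives 74.5%, an average clock from the start of 0.0132 h⁻¹ against 0.0230 h⁻¹ in south-west, so 2.50 times the Z bought 1.74 times the clock.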